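Retrosynthesis: the vinylic C–Br bond on the exocyclic carbon is cut first (bromine addition and HBr loss on a 5-methylene lactone). The C5=CH2 bond is then hydrated back to a 5-hydroxy-5-methylbutenolide.
Enabling feature: in the ring O1–C2(=O)–C3=C4(Br)–C5, both carbons flanking O1 carry oxygen, so the ring is a furan plus O2. Cutting C2=O and C5–OH leaves a furan with H on C2, the 1-acetoxybutyl group on C3, Br on C4 and CH3 on C5, and C2 holds the only ring hydrogen.
That furan is cut at C5–CH3 (furyllithium + MeI) and at C3–C1' (4-bromo-3-furyllithium + butanoyl Weinreb amide), which leads back to 3,4-dibromofuran.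
Forward: the five-membered ring is bought as the furan and no lasting ring is built. The butanoyl chain is joined first, followed by ketone reduction, C5 methylation, acetate installation, ring oxidation with singlet oxygen, dehydration and bromination/dehydrobromination.
Stereochemistry: the single centre C1' (R) comes from a Corey–Bakshi–Shibata reduction of the furyl ketone, and its C–O bond is never broken afterwards. The Z geometry (vinylic Br syn to O1) arises because the C4 bromine would clash with the vinylic bromine in the E isomer.
Key step: step 7

Remark: lactone numbering (O1, C2 carbonyl, C3, C4, C5; C1' = carbinol carbon) is also used for the furans, because the atoms map one to one. 3,4-Dibromofuran and N-methoxy-N-methylbutanamide are assumed to be purchasable.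

Step 1
Reactants: 1 3,4-dibromofuran; 2 N-methoxy-N-methylbutanamide
Product: 5 1-(4-bromofuran-3-yl)butan-1-one, via 4-bromo-3-furyllithium 3 (not isolated), via tetrahedral lithium alkoxide 4 (not isolated)
Conditions: n-BuLi (1.0 equiv), Et2O, −78 °C; then 2, −78 → 0 °C; then 1 M HCl
Reagents that add atoms: none
Why: Bromine–lithium exchange at one of the two equivalent C–Br bonds outruns α-deprotonation and lithium migration at −78 °C in Et2O, and the Weinreb ketone synthesis holds the carbonyl as chelated alkoxide 4 until the acid quench, so only one acylation takes place and the second bromine stays for C4 of the target.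

Step 2
Reactants: 5 1-(4-bromofuran-3-yl)butan-1-one
Product: 6 (R)-1-(4-bromofuran-3-yl)butan-1-ol
Conditions: (S)-2-methyl-CBS-oxazaborolidine [(3aS)-1-methyl-3,3-diphenyltetrahydro-1H,3H-pyrrolo[1,2-c][1,3,2]oxazaborole, 10 mol %], BH3·SMe2, THF, −20 °C, slow addition of 5; then MeOH
Reagents that add atoms: none
Why: In the Corey–Bakshi–Shibata reduction the ketone binds the ring boron of the catalyst–BH3 complex through the lone pair anti to the larger, flat 4-bromofuryl group, so hydride is passed to the Si face through a six-membered transition state and C1' is set as R, the sense established for aryl n-alkyl ketones with the (S)-catalyst.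

Step 3
Reactants: 6 (R)-1-(4-bromofuran-3-yl)butan-1-ol
Product: 7 (R)-[1-(4-bromofuran-3-yl)butoxy](tert-butyl)dimethylsilane
Conditions: TBSCl, imidazole, DMF, rt
Reagents that add atoms: tert-butyldimethylsilyl chloride, CC(C)(C)[Si](C)(C)Cl
Why: Imidazole-promoted O-silylation of a secondary alcohol leaves the C1'–O bond intact, removes the acidic and lithium-directing hydroxyl before the metalation, and puts a bulky group beside the C2 hydrogen that has to survive step 4.

Step 4
Reactants: 7 (R)-[1-(4-bromofuran-3-yl)butoxy](tert-butyl)dimethylsilane
Product: 9 (R)-[1-(4-bromo-5-methylfuran-3-yl)butoxy](tert-butyl)dimethylsilane, via 5-lithiofuran 8 (not isolated)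
Conditions: LiN(i-Pr)2 (commercial solution), THF, −78 °C; then MeI, −78 °C → rt
Reagents that add atoms: iodomethane, CI
Why: Deprotonative lithiation followed by SN2 alkylation: LiN(i-Pr)2 is just basic enough to remove the α-hydrogen acidified by the adjacent C4 bromine, as is known for 3-bromofuran, whereas the C2 hydrogen is unactivated and screened by the silyloxybutyl group, the amide base does not exchange the bromine, and the 5-lithio-4-bromo arrangement is already the resting point of a halogen dance.

Step 5
Reactants: 9 (R)-[1-(4-bromo-5-methylfuran-3-yl)butoxy](tert-butyl)dimethylsilane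
Product: 10 (R)-1-(4-bromo-5-methylfuran-3-yl)butan-1-ol
Conditions: n-Bu4NF, THF, 0 °C → rt
Reagents that add atoms: none
Why: Fluoride-driven desilylation breaks the Si–O and not the C1'–O bond, so the configuration is kept, and it avoids the acid that could ionise the furylic carbinol.

Step 6
Reactants: 10 (R)-1-(4-bromo-5-methylfuran-3-yl)butan-1-ol
Product: 11 (R)-1-(4-bromo-5-methylfuran-3-yl)butyl acetate
Conditions: Ac2O, Et3N, 4-(dimethylamino)pyridine (cat), CH2Cl2, 0 °C → rt
Reagents that add atoms: acetic anhydride, CC(=O)OC(C)=O
Why: Nucleophile-catalysed O-acylation proceeds with retention at C1' and installs the acetate of the target while the ring is still a robust furan and not yet a base-sensitive butenolide.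

Step 7
Reactants: 11 (R)-1-(4-bromo-5-methylfuran-3-yl)butyl acetate; 12 dioxygen
Product: 14 (R)-1-(4-bromo-5-hydroxy-5-methyl-2-oxo-2,5-dihydrofuran-3-yl)butyl acetate (C5 epimers), via endoperoxide 13 (not isolated)
Conditions: O2 (bubbled), hν (white LED), 5,10,15,20-tetraphenylporphyrin (cat), CH2Cl2, −78 °C; then i-Pr2NEt, −78 °C → rt
Reagents that add atoms: dioxygen 12, O=O
Why: Energy transfer from the excited porphyrin turns 12 into singlet oxygen, which acts as the dienophile and adds suprafacially to C2 and C5 of the furan diene in a concerted [4+2] cycloaddition; the C5 methyl and C3 alkyl groups make up for the electron withdrawal by bromine, and endoperoxide 13 persists at −78 °C. The hindered amine, added only after irradiation so that it cannot quench singlet oxygen, takes the bridgehead hydrogen at C2, the O–O bond breaks (Kornblum–DeLaMare fragmentation), C2 becomes the lactone carbonyl and the oxygen left on C5 becomes the hemiketal hydroxyl. The closest known reaction type is the dye-sensitised photooxygenation of alkylfurans with a hindered amine base to 5-hydroxyfuran-2(5H)-ones. The only ring closed is the six-membered 1,2-dioxene ring of 13, formed by cycloaddition and opened again in the same flask, so the ring O1–C2–C3–C4–C5 of the furan passes unchanged into the lactone. C5 is formed without control as two epimers that interconvert through the open keto acid, which does no harm because step 8 makes C5 trigonal, and C1' is not involved. The selectivity needed is regiocontrol over which α-carbon becomes the carbonyl, and it is built into 11 because C2 carries the only bridgehead hydrogen while C5 is blocked by methyl; chemoselectivity follows from the furan being the only electron-rich π system present.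

Step 8
Reactants: 14 (R)-1-(4-bromo-5-hydroxy-5-methyl-2-oxo-2,5-dihydrofuran-3-yl)butyl acetate
Product: 15 (R)-1-(4-bromo-5-methylene-2-oxo-2,5-dihydrofuran-3-yl)butyl acetate
Conditions: P4O10, CH2Cl2, reflux
Reagents that add atoms: none
Why: Dehydration of 5-hydroxy-5-methylbutenolides with P4O10 is a standard entry to 5-methylene lactones: the hemiketal hydroxyl is activated and leaves from C5 with help from O1, a methyl hydrogen is the only β-hydrogen available, and the C1' acetate holds because a cation next to the electron-poor C3 is too costly to form.

Step 9
Reactants: 15 (R)-1-(4-bromo-5-methylene-2-oxo-2,5-dihydrofuran-3-yl)butyl acetate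
Product: 17 (R)-1-[(Z)-4-bromo-5-(bromomethylene)-2-oxo-2,5-dihydrofuran-3-yl]butyl acetate (target), via tribromide 16 (not isolated)
Conditions: Br2 (1.0 equiv), CH2Cl2, 0 °C; then i-Pr2NEt, 0 °C → rt
Reagents that add atoms: bromine, BrBr
Why: Electrophilic bromine addition takes place at the exocyclic enol-ester double bond, the only electron-rich π bond left, and the hindered amine then removes HBr from the C5–Br/CH2Br pair of 16 (dehydrobromination assisted by O1), giving the Z isomer because the E isomer would force the vinylic bromine against the C4 bromine, while the bulk of the amine keeps it from adding to C4 and expelling bromide or the allylic acetate.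

Compound list
1 | 3,4-dibromofuran | Brc1cocc1Br | starting material
2 | N-methoxy-N-methylbutanamide | CCCC(=O)N(C)OC | starting material
3 | 4-bromo-3-furyllithium (formed in the flask) | [Li]c1cocc1Br | intermediate
4 | lithium 1-(4-bromofuran-3-yl)-1-[methoxy(methyl)amino]butan-1-olate (formed in the flask) | CCCC(O[Li])(N(C)OC)c1cocc1Br | intermediate
5 | 1-(4-bromofuran-3-yl)butan-1-one | CCCC(=O)c1cocc1Br | intermediate
6 | (R)-1-(4-bromofuran-3-yl)butan-1-ol | CCC[C@@H](O)c1cocc1Br | intermediate
7 | (R)-[1-(4-bromofuran-3-yl)butoxy](tert-butyl)dimethylsilane | CCC[C@@H](O[Si](C)(C)C(C)(C)C)c1cocc1Br | intermediate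
8 | (R)-[1-(4-bromo-5-lithiofuran-3-yl)butoxy](tert-butyl)dimethylsilane (formed in the flask) | CCC[C@@H](O[Si](C)(C)C(C)(C)C)c1coc([Li])c1Br | intermediate
9 | (R)-[1-(4-bromo-5-methylfuran-3-yl)butoxy](tert-butyl)dimethylsilane | CCC[C@@H](O[Si](C)(C)C(C)(C)C)c1coc(C)c1Br | intermediate
10 | (R)-1-(4-bromo-5-methylfuran-3-yl)butan-1-ol | CCC[C@@H](O)c1coc(C)c1Br | intermediate
11 | (R)-1-(4-bromo-5-methylfuran-3-yl)butyl acetate | CCC[C@@H](OC(C)=O)c1coc(C)c1Br | intermediate
12 | dioxygen | O=O | starting material
13 | (R)-1-(6-bromo-1-methyl-2,3,7-trioxabicyclo[2.2.1]hept-5-en-5-yl)butyl acetate (both facial adducts, formed in the flask) | CCC[C@@H](OC(C)=O)C1=C(Br)C2(C)OOC1O2 | intermediate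
14 | (R)-1-(4-bromo-5-hydroxy-5-methyl-2-oxo-2,5-dihydrofuran-3-yl)butyl acetate (C5 epimers) | CCC[C@@H](OC(C)=O)C1=C(Br)C(C)(O)OC1=O | intermediate
15 | (R)-1-(4-bromo-5-methylene-2-oxo-2,5-dihydrofuran-3-yl)butyl acetate | CCC[C@@H](OC(C)=O)C1=C(Br)C(=C)OC1=O | intermediate
16 | (R)-1-[4,5-dibromo-5-(bromomethyl)-2-oxo-2,5-dihydrofuran-3-yl]butyl acetate (C5 epimers, formed in the flask) | CCC[C@@H](OC(C)=O)C1=C(Br)C(Br)(CBr)OC1=O | intermediate
17 | (R)-1-[(Z)-4-bromo-5-(bromomethylene)-2-oxo-2,5-dihydrofuran-3-yl]butyl acetate | CCC[C@@H](OC(C)=O)C1=C(Br)/C(=C/Br)OC1=O | target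

Total step count: 9
Longest linear sequence: 9 steps (1 → 17)

Steps most likely to fail

(a) Step 7.
- Risk: the cycloaddition may be sluggish because bromine lowers the electron density of the furan. The endoperoxide may also collapse unselectively on warming (O–O homolysis or rearrangement) before the amine has removed the bridgehead hydrogen.
- Fallback: a light-free, two-stage ionic oxidation that sets out from 11.
- NBS, NaHCO3, acetone–H2O, −15 °C should open the furan to the cis-keto-enal (4R,5E)-6-bromo-5-formyl-7-oxooct-5-en-4-yl acetate F1, in which only the former C2–H terminus can appear as an aldehyde.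
- A Pinnick oxidation (NaClO2, NaH2PO4, 2-methyl-2-butene, t-BuOH–H2O, rt) should then convert the formyl group into the acid (E)-2-[(R)-1-acetoxybutyl]-3-bromo-4-oxopent-2-enoic acid F2.
- The carboxyl and acetyl groups of this acid are cis on the double bond, so it should close by itself to the lactol. The route is rejoined at 14.

(b) Step 9.
- Risk: the amine or bromide may attack C4 with loss of the ring bromine or of the allylic acetate. Acetic acid may be eliminated from the side chain, and geometric control in the loss of HBr may be incomplete.
- Fallback: a base-free endgame that sets out from 14 and puts the bromine on the methyl carbon before the dehydration.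
- Br2, HBr (cat), AcOH, rt should brominate the only enolisable position through the open keto-acid tautomer. This should give (R)-1-[4-bromo-5-(bromomethyl)-5-hydroxy-2-oxo-2,5-dihydrofuran-3-yl]butyl acetate F3.
- P4O10 in refluxing CH2Cl2 should dehydrate this lactol directly to the bromomethylene lactone, under the same steric bias for the Z isomer. The route is rejoined at 17 without passing through 15 and 16.

(c) Step 2.
- Risk: facial selectivity may be poor, because an n-propyl chain and a flat five-membered heteroaryl group differ less in size than the groups of a standard aryl methyl ketone. Uncatalysed background reduction by borane may also erode selectivity.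
- Fallback: resolution in place of asymmetric catalysis, setting out from 5.
- NaBH4 in MeOH at 0 °C should give rac-1-(4-bromofuran-3-yl)butan-1-ol F4.
- Burkholderia cepacia lipase with vinyl acetate in t-BuOMe should acylate the (R)-enantiomer preferentially, following the empirical size rule for lipase acylation of secondary alcohols. This should give (R)-1-(4-bromofuran-3-yl)butyl acetate F5 and leave (S)-1-(4-bromofuran-3-yl)butan-1-ol F6, and the two are separable by chromatography.
- K2CO3 in MeOH cleaves the acetate, and the route is rejoined at 6.
- The unwanted alcohol can be oxidised with MnO2 back to 5 and recycled.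

Further compounds
F1 | step 7 | (4R,5E)-6-bromo-5-formyl-7-oxooct-5-en-4-yl acetate | CCC[C@@H](OC(C)=O)/C(C=O)=C(\Br)C(C)=O
F2 | step 7 | (E)-2-[(R)-1-acetoxybutyl]-3-bromo-4-oxopent-2-enoic acid | CCC[C@@H](OC(C)=O)/C(C(=O)O)=C(\Br)C(C)=O
F3 | step 9 | (R)-1-[4-bromo-5-(bromomethyl)-5-hydroxy-2-oxo-2,5-dihydrofuran-3-yl]butyl acetate (C5 epimers) | CCC[C@@H](OC(C)=O)C1=C(Br)C(O)(CBr)OC1=O
F4 | step 2 | rac-1-(4-bromofuran-3-yl)butan-1-ol | CCCC(O)c1cocc1Br
F5 | step 2 | (R)-1-(4-bromofuran-3-yl)butyl acetate | CCC[C@@H](OC(C)=O)c1cocc1Br
F6 | step 2 | (S)-1-(4-bromofuran-3-yl)butan-1-ol | CCC[C@H](O)c1cocc1Br
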